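## Structural features

The target is a 2(5H)-furanone (butenolide), numbered here O1, C2 (lactone carbonyl), C3, C4, C5, with the exocyclic bromomethylene carbon as C6 and the side chain as C1'–C4'. C3 carries the 1-acetoxybutyl chain, C4 a bromine and C5 the exocyclic (Z)-CHBr group, so the ring alkene C3=C4 is tetrasubstituted and cross-conjugated with the enol-ester alkene C5=C6. The only stereocentre is C1' (R). It has no stereogenic neighbour, so its configuration must come from a reagent or catalyst. The fragile points are:
- the γ-ylidene butenolide, a dienyl ester sensitive to light, nucleophiles and oligomerisation;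
- the C4–Br bond, a vinylogous acyl bromide open to addition–elimination;
- the enol-lactone linkage O1–C5;
- the C1' acetate, which is allylic and base-labile.

The real difficulty is to place four different groups around C3=C4 in the right order while setting an isolated stereocentre, and then to install the (Z)-bromomethylene without disturbing either. The key step uses the fact that C1'(O)–C3(=C4–Br)–C2(=O) is the retron of a β-bromo Morita–Baylis–Hillman adduct, with the C2 carbonyl and C5 cis on C3=C4, which is what a bromo-aldol on a C5-masked ynoate delivers.

## Logic of the disconnections

**16 to 14.** The C6–Br bond of 16 is cut first, because a vinylic bromine on an enol-ester alkene is best introduced last. This leads back to 14 through the non-isolated halogen adduct 15. The gain is that the sensitive bromomethylene is absent from every earlier intermediate. The forward step must add halogen only to C5=C6 and then lose HBr towards the Z geometry, without attack at C4–Br or at the C1' acetate.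

**14 to 13.** The C5=C6 double bond of 14 is traced to the C5 hydroxyl and methyl group of 13 by adding water. This removes the polymerisable diene and gives a stable ring tautomer of a cis keto acid. The forward demand is a dehydration that is acidic enough to ionise a tertiary lactol yet spares the allylic acetate.

**13 to 11.** Cutting O1–C2 of 13 and returning C5 to the ketone level gives the open keto ester 12, and masking its ketone gives 11. The ring is cut here because a cis arrangement of ester and ketone on C3=C4 closes by itself, so no ring-forming reagent is needed. The forward demand is that 11 has the E geometry (ester cis to C5) and that the acetate survives the aqueous acid that opens the ketal.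

**11 to 10.** The acetyl C–O bond is cut to give 10. The acetate is put on before the lactol exists, so that only one hydroxyl is present and no pseudo-acid acylation can compete. The forward demand is a mild acylation of a hindered allylic alcohol.

**10 to 5, 6 and 7.** The C3–C1' bond and the C4–Br bond of 10 are cut together. This returns the ynoate 5, the aldehyde 6 and the bromide source 7, through the non-isolated intermediates 8 and 9. One operation then assembles every carbon of 16 except the acetyl group, places bromine at C4 and sets C1'. The forward step must deliver:
- β-regioselective bromide addition to 5;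
- attack on one face of 6;
- an alkene geometry with the ester cis to C5;
- survival of the ketal.

The methyl ester and the acyclic dimethyl ketal of 5 are kept deliberately. The ester is the silyl acceptor that polarises the alkyne. The acyclic ketal is electronically deactivated towards ionisation in the key step, yet can still be opened later under acid mild enough for the acetate, which a cyclic ketal at this electron-poor position would not allow.

**5 to 2 and 3.** The C2–C3 bond of 5 is cut between the ester carbon and the alkyne. This gives the terminal alkyne 2 and the one-carbon acylating agent 3, joined through the acetylide 4. The only demand is that the ketal tolerates a strong base, which it does.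

**2 to 1.** The two ketal C–O bonds of 2 are cut to give 1. Masking is needed because a free ketone would direct halide to the wrong alkyne carbon in the key step. The demand is ketalisation of a conjugated ynone without conjugate addition of the alcohol.

## Other disconnections considered

**Alternative 1:** The cut runs through C4–C5 and O1–C5. C5 and C6 arrive together as ethynyltrimethylsilane A2, and the remainder is 2-[(1R)-1-acetoxybutyl]-3,3-dibromoprop-2-enoic acid A1.

- Forward key step: Pd(PPh3)4 (zerovalent palladium), CuI (monovalent copper) and Et3N would couple A2 at the bromine cis to the carboxyl group. The carboxylate would then add across the new alkyne in a 5-exo-dig anti sense and close the ring to (1R)-1-[(5Z)-4-bromo-2-oxo-5-(trimethylsilylmethylidene)-2,5-dihydrofuran-3-yl]butyl acetate A3. Ipso bromodesilylation with retention would then lead to 16.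
- In its favour: the exocyclic geometry would be fixed by a stereospecific anti addition and a stereoretentive substitution. On this point it is better than the chosen plan, whose step 7 relies on a steric preference in an elimination. It also needs neither the lactol dehydration nor an amidine base at the end.
- Against it here: the two bromines of A1 differ only in what stands cis to them. Oxidative addition should favour the less hindered one, which is not necessarily the one required. The bromine that must remain becomes the activated C4–Br of A3 and could couple a second time. A1 would also have to be made enantiopure by a carbonyl dibromo-olefination next to an enolisable, acetoxy-bearing stereocentre, which puts C1' at risk before the key step.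
- Comparison: both plans rest on a key step that is untested on the actual substrate, so they are equal there. The chosen plan creates C1' and the C3=C4 substitution pattern in one catalytic operation, whereas this alternative needs a separate asymmetric step and would probably be longer overall.

**Alternative 2:** The cut is a change of oxidation level, not of skeleton. The C2 carbonyl and the C5 hydroxyl are traced back to the furan (1R)-1-[4-bromo-5-methyl-2-(trimethylsilyl)furan-3-yl]butyl acetate A4.

- Forward key step: singlet oxygen would be generated from dioxygen A5 with visible light and rose bengal (the disodium salt of 4,5,6,7-tetrachloro-2',4',5',7'-tetraiodofluorescein). It would add across C2 and C5, and silicon would migrate from C2 to the peroxide oxygen. Loss of the silyl group would leave (1R)-1-(4-bromo-5-hydroxy-5-methyl-2-oxo-2,5-dihydrofuran-3-yl)butyl acetate A6, which is the same compound as 13.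
- In its favour: the position of the carbonyl is dictated by silicon, the conditions are neutral, and the reaction type is well established for 2-silylfurans. In precedent and in mildness towards the acetate it is better than steps 3 and 5 of the chosen plan.
- Against it here: A4 is a furan with four different substituents. Bromine, methyl, silicon and the chiral side chain would each need their own regiocontrolled introduction, and C1' would need a separate asymmetric step. This should cost clearly more steps than the three that lead to 10.
- Comparison: from A6 onwards the alternative needs the same dehydration and bromination–elimination as steps 6 and 7, so the two plans are equal in the endgame. The chosen plan is shorter and builds the substitution pattern convergently; the alternative is the safer one at the oxidation-level adjustment.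

**Alternative 3:** The cut removes C2. The bonds C3–C2 and C2–O1 are broken and C2 returns as carbon monoxide A8. The precursor is the β-iodo-α-bromo enone (3E,5R)-3-bromo-4-iodo-2-oxooct-3-en-5-yl acetate A7.

- Forward key step: PdCl2(PPh3)2 (a divalent palladium precatalyst, reduced in the flask to zerovalent palladium) would insert into the C–I bond. Insertion of A8 would give an acylpalladium at C3. The enol oxygen of the methyl ketone, formed with Et3N, would capture it and close the ring to (1R)-1-(4-bromo-5-methylidene-2-oxo-2,5-dihydrofuran-3-yl)butyl acetate A9, which is the same compound as 14.
- In its favour: the exocyclic methylene would be formed in the ring-closing step itself. Ketal hydrolysis and lactol dehydration would both be avoided, so in step economy after the key step it is better than the chosen plan.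
- Against it here: A7 is a tetrasubstituted dihaloalkene that must carry iodine and bromine on defined carbons with defined geometry. Polar addition of a mixed halogen to the corresponding ynone would be expected to place the halogens the other way round. The C4–Br bond of A9 is itself a good partner for zerovalent palladium, so over-reaction is a concern. A9 is also a polymerisable diene that would be formed in the presence of amine and metal, and a toxic gas has to be handled.
- Comparison: both plans still need step 7, so they are equal there. The chosen plan moves the difficulty into a single catalytic C–C bond formation from a simple ynoate, whereas this alternative moves it into the synthesis of A7, which is not obviously shorter or more selective.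

Key step: step 3

Assumption: the oxazaborolidinium ion in step 3 follows the usual formyl C–H···O binding model, and the catalyst, derived from α,α-diphenylprolinol, is used as the enantiomer that leaves the Si face of butanal open.

## Route

Step 1
Reactants: 1 but-3-yn-2-one
Product: 2 3,3-dimethoxybut-1-yne
Conditions: HC(OMe)3 (1.5 equiv), MeOH, p-TsOH·H2O (1 mol%), 0 °C → rt; K2CO3; distillation (1 is a volatile lachrymator, closed apparatus in a hood)
Reagents that add atoms: trimethyl orthoformate, COC(OC)OC
Why: Acid-catalysed ketalisation by the orthoester method; the orthoformate removes the water of reaction as methyl formate and so drives a conjugation-deactivated carbonyl to the ketal, while conjugate addition of methanol to the ynone is slow under acid at 0 °C and is stopped by neutralising before distillation.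

Step 2
Reactants: 2 3,3-dimethoxybut-1-yne; 3 methyl chloroformate
Product: 5 methyl 4,4-dimethoxypent-2-ynoate, via lithium acetylide 4 (not isolated)
Conditions: n-BuLi (1.05 equiv), THF, −78 °C; then ClCO2Me (1.3 equiv), −78 → 0 °C
Reagents that add atoms: none
Why: Deprotonation of the terminal alkyne by n-BuLi gives acetylide 4, which is C-acylated by the chloroformate (standard alkynoate synthesis); the ketal is inert to base, and low temperature with an excess of 3 keeps 4 from adding to the product.

Step 3
Reactants: 5 methyl 4,4-dimethoxypent-2-ynoate; 6 butanal; 7 bromotrimethylsilane
Product: 10 methyl (E)-3-bromo-2-[(R)-1-hydroxybutyl]-4,4-dimethoxypent-2-enoate, via silyl allenolate 8 (not isolated), via aldol silyl ether 9 (not isolated)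
Conditions: 3,3-diphenyl-1-(o-tolyl)tetrahydro-1H,3H-pyrrolo[1,2-c][1,3,2]oxazaborole (20 mol%, the enantiomer that delivers the required C1' configuration) + HNTf2 (20 mol%), 6 (1.5 equiv), 7 (1.3 equiv, added last), CH2Cl2, −78 °C; then citric acid, MeOH, 0 °C
Reagents that add atoms: none
Why: Me3SiBr silylates the ester carbonyl of 5 and delivers bromide to the β-carbon C4 (conjugate addition), giving the β-bromo silyl allenolate 8, whose central carbon C3 attacks butanal bound to the boron of the chiral oxazaborolidinium ion in an open Mukaiyama-type transition state; silyl transfer to the aldolate oxygen frees the catalyst and leaves silyl ether 9, which methanolic citric acid cleaves to 10 (ketal exchange in methanol is degenerate). The closest known reaction type is the Lewis-acid three-component halo-aldol of alkynoates, aldehydes and halide donors, including its enantioselective oxazaborolidinium version with Me3SiI that gives β-iodo Morita–Baylis–Hillman esters; here the halide donor is Me3SiBr and the ynoate is β-substituted. No ring closes. C1' is set by the catalyst: the aldehyde binds to boron anti to its propyl chain with the formyl hydrogen against the ring oxygen, the aryl groups cover one face, and attack on the open Si face gives the R carbinol. Regioselectivity (bromide at C4, not C3) is secured by the ketal, which leaves the ester as the only group that polarises the alkyne. Alkene geometry is secured by the allenolate: its nucleophilic π lobe at C3 lies in the plane of the two C4 substituents, so the aldehyde enters past the small bromine and not past the quaternary ketal carbon, which places the ester cis to C5 (E). Chemoselectivity (survival of the ketal) rests on −78 °C and on the poor stability of an oxocarbenium ion next to the electron-poor alkyne or alkene; should some ionisation occur after the C–C bond is made, the cis ester would capture it and steps 4 and 5 would still lead to 13.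

Step 4
Reactants: 10 methyl (E)-3-bromo-2-[(R)-1-hydroxybutyl]-4,4-dimethoxypent-2-enoate
Product: 11 methyl (E)-2-[(R)-1-acetoxybutyl]-3-bromo-4,4-dimethoxypent-2-enoate
Conditions: Ac2O (1.5 equiv), pyridine, DMAP (5 mol%), CH2Cl2, 0 °C → rt
Reagents that add atoms: acetic anhydride, CC(=O)OC(C)=O
Why: DMAP-catalysed acyl transfer (through the N-acetylpyridinium ion) acetylates the hindered secondary allylic alcohol; the basic medium leaves ketal, ester and vinyl bromide alone, and C1' keeps its configuration because only the O–H bond reacts.

Step 5
Reactants: 11 methyl (E)-2-[(R)-1-acetoxybutyl]-3-bromo-4,4-dimethoxypent-2-enoate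
Product: 13 (1R)-1-(4-bromo-5-hydroxy-5-methyl-2-oxo-2,5-dihydrofuran-3-yl)butyl acetate as both C5 epimers, via keto ester 12 (not isolated)
Conditions: CF3CO2H–H2O (9:1), CH2Cl2, 0 °C → rt
Reagents that add atoms: water, O
Why: Acid-catalysed ketal hydrolysis gives keto ester 12, whose ketone hydrate is held cis to the ester on the tetrasubstituted alkene and closes onto it (5-exo-trig intramolecular transesterification with loss of methanol) to give lactol 13, the ring tautomer of a cis-β-acylacrylic acid; participation of the cis ester carbonyl in the ketal ionisation leads to the same product. A secondary acetate tolerates aqueous CF3CO2H at room temperature, and the C5 epimers are of no consequence because C5 becomes sp2 in step 6.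

Step 6
Reactants: 13 (1R)-1-(4-bromo-5-hydroxy-5-methyl-2-oxo-2,5-dihydrofuran-3-yl)butyl acetate
Product: 14 (1R)-1-(4-bromo-5-methylidene-2-oxo-2,5-dihydrofuran-3-yl)butyl acetate
Conditions: P4O10 (3 equiv), CH2Cl2, reflux; filtered, washed with aq. NaHCO3 and used at once
Reagents that add atoms: none
Why: Dehydration of a tertiary lactol (E1 through the phosphorylated hydroxyl and the O1-stabilised C5 cation, with proton loss from the methyl group), the standard entry to 5-methylene-2(5H)-furanones from 5-hydroxy-5-methyl precursors, 4-bromo examples included; the heterogeneous, water-free acid spares the acetate.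

Step 7
Reactants: 14 (1R)-1-(4-bromo-5-methylidene-2-oxo-2,5-dihydrofuran-3-yl)butyl acetate
Product: 16 (1R)-1-[(5Z)-4-bromo-5-(bromomethylidene)-2-oxo-2,5-dihydrofuran-3-yl]butyl acetate, via tribromide 15 (not isolated)
Conditions: Br2 (1.05 equiv), CH2Cl2, 0 °C, dark; volatiles removed; then DBU (1,8-diazabicyclo[5.4.0]undec-7-ene, 1.1 equiv), CH2Cl2, −20 → 0 °C
Reagents that add atoms: bromine, BrBr
Why: Electrophilic bromine addition goes to the electron-rich exocyclic enol-ester alkene C5=C6 and not to the electron-poor tetrasubstituted C3=C4, giving 15; DBU then removes HBr across C5–C6 (the bromination–dehydrobromination sequence used for 5-(bromomethylene)furanones). The Z isomer should prevail because it keeps the new bromine on the O1 side, away from the C4 bromine, and C1' is not involved.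

## Compound list

1 | but-3-yn-2-one | CC(=O)C#C | starting material
2 | 3,3-dimethoxybut-1-yne | C#CC(C)(OC)OC | intermediate
3 | methyl chloroformate | COC(Cl)=O | starting material
4 | (3,3-dimethoxybut-1-yn-1-yl)lithium | [Li]C#CC(C)(OC)OC | intermediate
5 | methyl 4,4-dimethoxypent-2-ynoate | COC(=O)C#CC(C)(OC)OC | intermediate
6 | butanal | CCCC=O | starting material
7 | bromotrimethylsilane | C[Si](C)(C)Br | starting material
8 | [(3-bromo-1,4,4-trimethoxypenta-1,2-dien-1-yl)oxy]trimethylsilane (β-bromo silyl allenolate, racemic allene axis) | COC(O[Si](C)(C)C)=C=C(Br)C(C)(OC)OC | intermediate
9 | methyl (E)-3-bromo-4,4-dimethoxy-2-[(R)-1-(trimethylsilyloxy)butyl]pent-2-enoate | CCC[C@@H](O[Si](C)(C)C)/C(C(=O)OC)=C(\Br)C(C)(OC)OC | intermediate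
10 | methyl (E)-3-bromo-2-[(R)-1-hydroxybutyl]-4,4-dimethoxypent-2-enoate | CCC[C@@H](O)/C(C(=O)OC)=C(\Br)C(C)(OC)OC | intermediate
11 | methyl (E)-2-[(R)-1-acetoxybutyl]-3-bromo-4,4-dimethoxypent-2-enoate | CCC[C@@H](OC(C)=O)/C(C(=O)OC)=C(\Br)C(C)(OC)OC | intermediate
12 | methyl (E)-2-[(R)-1-acetoxybutyl]-3-bromo-4-oxopent-2-enoate | CCC[C@@H](OC(C)=O)/C(C(=O)OC)=C(\Br)C(C)=O | intermediate
13 | (1R)-1-(4-bromo-5-hydroxy-5-methyl-2-oxo-2,5-dihydrofuran-3-yl)butyl acetate (both C5 epimers) | CCC[C@@H](OC(C)=O)C1=C(Br)C(C)(O)OC1=O | intermediate
14 | (1R)-1-(4-bromo-5-methylidene-2-oxo-2,5-dihydrofuran-3-yl)butyl acetate | CCC[C@@H](OC(C)=O)C1=C(Br)C(=C)OC1=O | intermediate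
15 | (1R)-1-[4,5-dibromo-5-(bromomethyl)-2-oxo-2,5-dihydrofuran-3-yl]butyl acetate (both C5 epimers) | CCC[C@@H](OC(C)=O)C1=C(Br)C(Br)(CBr)OC1=O | intermediate
16 | (1R)-1-[(5Z)-4-bromo-5-(bromomethylidene)-2-oxo-2,5-dihydrofuran-3-yl]butyl acetate | CCC[C@@H](OC(C)=O)C1=C(Br)/C(=C/Br)OC1=O | target

## Step count and least certain steps

Total steps: 7. Longest linear sequence: 7 steps (1 to 16).

**Step 3 (key step).** The most likely failure is slow bromide transfer from Me3SiBr at −78 °C. Warming to compensate would let an uncatalysed background reaction erode facial selectivity, would bring the ketal closer to ionisation, and would allow the ketal oxygens to compete with the aldehyde for boron. The fallback separates C–C bond formation from stereocontrol. It sets out from 5 and 6 and comes back at 10. A stoichiometric, achiral bromo-aldol with MgBr2·OEt2 in CH2Cl2 at 0 °C would give racemic methyl (E)-3-bromo-2-(1-hydroxybutyl)-4,4-dimethoxypent-2-enoate F1. Oxidation with Dess–Martin periodinane would give methyl (E)-3-bromo-2-butanoyl-4,4-dimethoxypent-2-enoate F2. A CBS reduction would then return 10, using (S)-1-methyl-3,3-diphenyltetrahydro-1H,3H-pyrrolo[1,2-c][1,3,2]oxazaborole (10 mol%) and BH3·SMe2 in THF at low temperature. The tetrasubstituted alkenyl group acts as the large substituent and n-propyl as the small one, which should lead to the R carbinol.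

**Step 5.** The ketal is electron-poor, so its opening may be slow, and prolonged exposure to aqueous acid would start to solvolyse the acetate. The fallback changes the order of events so that no acetate is present during hydrolysis. It sets out from 10 and comes back at 14. Aqueous HCl in THF (rt to 40 °C) would give (5RS)-4-bromo-5-hydroxy-3-[(1R)-1-hydroxybutyl]-5-methylfuran-2(5H)-one F3. Ac2O with a catalytic amount of H2SO4 would acetylate both hydroxyls to (1R)-1-(5-acetoxy-4-bromo-5-methyl-2-oxo-2,5-dihydrofuran-3-yl)butyl acetate F4. On warming, F4 would lose acetic acid from C5 and its methyl group to give 14, as in the classical preparation of 5-methylene butenolides from cis-β-acetylacrylic acids.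

**Step 6.** The acid may promote ionisation at the allylic C1'–O bond, or the diene may oligomerise as it forms. The fallback replaces the acid-mediated E1 dehydration by substitution and base-induced elimination. It sets out from 13 and comes back at 14. SOCl2 with catalytic N,N-dimethylformamide would convert the lactol into the pseudo-acid chloride (1R)-1-(4-bromo-5-chloro-5-methyl-2-oxo-2,5-dihydrofuran-3-yl)butyl acetate F5. Et3N in CH2Cl2 at 0 °C would then remove HCl across C5 and the methyl group.

**Step 7.** Possible failures are:
- incomplete Z selectivity in the elimination;
- addition–elimination of the base at C4;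
- base-induced loss of the acetate;
- bromine addition that is not confined to C5=C6.

The fallback places the C6 bromine before the ring is closed and uses no amine base. It sets out from 11 and comes back at 16. Bromination of the ketal through its enol ether (Br2 in MeOH, 0 °C to rt) can only occur on the methyl side and would give methyl (E)-2-[(R)-1-acetoxybutyl]-3,5-dibromo-4,4-dimethoxypent-2-enoate F6. Aqueous CF3CO2H, as in step 5, would give (1R)-1-[4-bromo-5-(bromomethyl)-5-hydroxy-2-oxo-2,5-dihydrofuran-3-yl]butyl acetate F7. Dehydration with P4O10, as in step 6, would lead to 16, and the same steric preference should favour the Z isomer.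

## Further compounds

F1 | step 3 | methyl (E)-3-bromo-2-(1-hydroxybutyl)-4,4-dimethoxypent-2-enoate (racemic) | CCCC(O)/C(C(=O)OC)=C(\Br)C(C)(OC)OC
F2 | step 3 | methyl (E)-3-bromo-2-butanoyl-4,4-dimethoxypent-2-enoate | CCCC(=O)/C(C(=O)OC)=C(\Br)C(C)(OC)OC
F3 | step 5 | (5RS)-4-bromo-5-hydroxy-3-[(1R)-1-hydroxybutyl]-5-methylfuran-2(5H)-one | CCC[C@@H](O)C1=C(Br)C(C)(O)OC1=O
F4 | step 5 | (1R)-1-(5-acetoxy-4-bromo-5-methyl-2-oxo-2,5-dihydrofuran-3-yl)butyl acetate (both C5 epimers) | CCC[C@@H](OC(C)=O)C1=C(Br)C(C)(OC(C)=O)OC1=O
F5 | step 6 | (1R)-1-(4-bromo-5-chloro-5-methyl-2-oxo-2,5-dihydrofuran-3-yl)butyl acetate (both C5 epimers) | CCC[C@@H](OC(C)=O)C1=C(Br)C(C)(Cl)OC1=O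
F6 | step 7 | methyl (E)-2-[(R)-1-acetoxybutyl]-3,5-dibromo-4,4-dimethoxypent-2-enoate | CCC[C@@H](OC(C)=O)/C(C(=O)OC)=C(\Br)C(CBr)(OC)OC
F7 | step 7 | (1R)-1-[4-bromo-5-(bromomethyl)-5-hydroxy-2-oxo-2,5-dihydrofuran-3-yl]butyl acetate (both C5 epimers) | CCC[C@@H](OC(C)=O)C1=C(Br)C(CBr)(O)OC1=O
A1 | alternative 1 | 2-[(1R)-1-acetoxybutyl]-3,3-dibromoprop-2-enoic acid | CCC[C@@H](OC(C)=O)C(C(=O)O)=C(Br)Br
A2 | alternative 1 | ethynyltrimethylsilane | C#C[Si](C)(C)C
A3 | alternative 1 | (1R)-1-[(5Z)-4-bromo-2-oxo-5-(trimethylsilylmethylidene)-2,5-dihydrofuran-3-yl]butyl acetate | CCC[C@@H](OC(C)=O)C1=C(Br)/C(=C/[Si](C)(C)C)OC1=O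
A4 | alternative 2 | (1R)-1-[4-bromo-5-methyl-2-(trimethylsilyl)furan-3-yl]butyl acetate | CCC[C@@H](OC(C)=O)c1c(Br)c(C)oc1[Si](C)(C)C
A5 | alternative 2 | dioxygen | O=O
A6 | alternative 2 | (1R)-1-(4-bromo-5-hydroxy-5-methyl-2-oxo-2,5-dihydrofuran-3-yl)butyl acetate (both C5 epimers) | CCC[C@@H](OC(C)=O)C1=C(Br)C(C)(O)OC1=O
A7 | alternative 3 | (3E,5R)-3-bromo-4-iodo-2-oxooct-3-en-5-yl acetate | CCC[C@@H](OC(C)=O)/C(I)=C(\Br)C(C)=O
A8 | alternative 3 | carbon monoxide | [C-]#[O+]
A9 | alternative 3 | (1R)-1-(4-bromo-5-methylidene-2-oxo-2,5-dihydrofuran-3-yl)butyl acetate | CCC[C@@H](OC(C)=O)C1=C(Br)C(=C)OC1=O
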